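**Retrosynthetic overview**

1. Target 17 ← fluoride removal of three silyl groups ← twofold Stille prenylation at C3' and C5' of ring B (dibromide 14) ← silyl-triflate opening of oxirane 13 at C3'' with loss of a methyl proton.
2. 13 ← catalyst-controlled epoxidation of C2''=C3'' in 12. Feature used: of the three C5 chains only the one on C8 of ring A is oxidised (OH on C2'', C3''=CH2); with Br in place of the prenyls at C3'/C5' of ring B, this alkene is the only C=C in 12.
3. 12 ← [RhCl(C2H4)2]2/chiral diene 1,4-addition of arylboronic acid 11 to C2 of chromone 7 (C2–C1' bond, C2 stereocentre); 11 ← 2,6-dibromophenol by silylation and para C–H borylation.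
4. 7 ← 7-hydroxychromone by O-(1,1-dimethylpropargyl)ation, semihydrogenation, Claisen shift to C8 and silylation.
5. Ring order: rings A and C arrive fused in 7-hydroxychromone, ring B is attached in step 8, and the oxirane is the only ring formed (step 9) and is opened again in step 10.

Key step: step 9

Remark: both phenols are carried as triisopropylsilyl ethers and the C2'' oxygen as a tert-butyldimethylsilyl ether. The antipode of the diene ligand in step 8 is assigned by analogy with additions to cyclic enones, and the antipode that proves to give (2S) is the one to use.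

**Route**

Step 1
Reactants: 1 7-hydroxychromone; 2 3-chloro-3-methylbut-1-yne
Product: 3 7-(2-methylbut-3-yn-2-yloxy)chromen-4-one
Conditions: CuCl2·2H2O (1 mol %), DBU, MeCN, 0 °C
Reagents that add atoms: none
Why: Copper-catalysed propargylic etherification of a phenol with a tertiary propargyl chloride should work well on the acidic 7-hydroxyl of the chromone, which is the only nucleophilic site.

Step 2
Reactants: 3 7-(2-methylbut-3-yn-2-yloxy)chromen-4-one
Product: 4 7-(2-methylbut-3-en-2-yloxy)chromen-4-one
Conditions: H2 (1 atm), Pd/CaCO3 poisoned with Pb(OAc)2 (Lindlar catalyst), quinoline, EtOAc, rt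
Reagents that add atoms: none
Why: Lindlar semihydrogenation of the terminal alkyne should stop at the alkene, since the poisoned palladium surface reduces neither the new vinyl group nor the conjugated C2=C3 bond of the chromone at a comparable rate.

Step 3
Reactants: 4 7-(2-methylbut-3-en-2-yloxy)chromen-4-one
Product: 6 7-hydroxy-8-(3-methylbut-2-enyl)chromen-4-one, via ortho-dienone 5 (not isolated)
Conditions: PhNEt2, 140 °C
Reagents that add atoms: none
Why: The aromatic Claisen rearrangement ([3,3] shift) of the 1,1-dimethylallyl ether delivers the allyl unit inverted, that is as a prenyl group, to C8 in preference to C6 because the C7–C8 bond of the benzopyranone has the higher double-bond character, and dienone 5 then tautomerises to the phenol.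

Step 4
Reactants: 6 7-hydroxy-8-(3-methylbut-2-enyl)chromen-4-one
Product: 7 8-(3-methylbut-2-enyl)-7-(triisopropylsilyloxy)chromen-4-one
Conditions: TIPSCl, imidazole, DMF, rt
Reagents that add atoms: triisopropylsilyl chloride, CC(C)[Si](Cl)(C(C)C)C(C)C
Why: Imidazole-promoted O-silylation of the phenol gives a bulky aryl silyl ether that should withstand the mildly basic aqueous media of steps 8 and 9.

Step 5
Reactants: 8 2,6-dibromophenol
Product: 9 (2,6-dibromophenoxy)triisopropylsilane
Conditions: TIPSOTf, 2,6-lutidine, CH2Cl2, 0 °C → rt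
Reagents that add atoms: triisopropylsilyl triflate, CC(C)[Si](OS(=O)(=O)C(F)(F)F)(C(C)C)C(C)C
Why: O-Silylation with the silyl triflate should overcome the low nucleophilicity of this acidic, doubly ortho-substituted phenol.

Step 6
Reactants: 9 (2,6-dibromophenoxy)triisopropylsilane
Product: 10 2-[3,5-dibromo-4-(triisopropylsilyloxy)phenyl]-4,4,5,5-tetramethyl-1,3,2-dioxaborolane
Conditions: [Ir(OMe)(cod)]2 (1.5 mol %), 4,4'-di-tert-butyl-2,2'-bipyridine (3 mol %), B2pin2, MTBE, 80 °C
Reagents that add atoms: bis(pinacolato)diboron, CC1(C)OB(OC1(C)C)B1OC(C)(C)C(C)(C)O1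
Why: Sterically controlled C–H borylation with [Ir(OMe)(cod)]2/bipyridine should take place only at the C–H para to oxygen, the one position without an ortho substituent, and leaves C–Br bonds intact.

Step 7
Reactants: 10 2-[3,5-dibromo-4-(triisopropylsilyloxy)phenyl]-4,4,5,5-tetramethyl-1,3,2-dioxaborolane
Product: 11 [3,5-dibromo-4-(triisopropylsilyloxy)phenyl]boronic acid
Conditions: NaIO4, NH4OAc, acetone/H2O, rt
Reagents that add atoms: water, O
Why: Oxidative glycol cleavage of the pinacol released in the hydrolysis equilibrium drives the boronic ester to the free boronic acid under near-neutral conditions that the aryl silyl ether tolerates.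

Step 8
Reactants: 7 8-(3-methylbut-2-enyl)-7-(triisopropylsilyloxy)chromen-4-one; 11 [3,5-dibromo-4-(triisopropylsilyloxy)phenyl]boronic acid
Product: 12 (2S)-2-[3,5-dibromo-4-(triisopropylsilyloxy)phenyl]-8-(3-methylbut-2-enyl)-7-(triisopropylsilyloxy)chroman-4-one
Conditions: [RhCl(C2H4)2]2 (2.5 mol %), (1S,4S)-2,5-diphenylbicyclo[2.2.2]octa-2,5-diene (5.5 mol %), KOH (10 mol %, aq), 1,4-dioxane/H2O 10:1, 40 °C, 11 (2 equiv)
Reagents that add atoms: none
Why: In this Hayashi–Miyaura asymmetric 1,4-addition the aryl–rhodium species of the monovalent metal inserts the C2=C3 bond of the chromone on one enantioface and water protonates the resulting oxa-π-allyl, so the diene ligand sets C2 (the (S,S) antipode is chosen because the (R,R) form arylates cyclic enones on the face that would correspond to (2R) here), while the C–Br bonds and the trisubstituted prenyl alkene are inert to the monovalent rhodium.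

Step 9
Reactants: 12 (2S)-2-[3,5-dibromo-4-(triisopropylsilyloxy)phenyl]-8-(3-methylbut-2-enyl)-7-(triisopropylsilyloxy)chroman-4-one
Product: 13 (2S)-2-[3,5-dibromo-4-(triisopropylsilyloxy)phenyl]-8-{[(2R)-3,3-dimethyloxiran-2-yl]methyl}-7-(triisopropylsilyloxy)chroman-4-one
Conditions: D-fructose-derived Shi ketone (1,2:4,5-di-O-isopropylidene-β-D-erythro-2,3-hexodiulo-2,6-pyranose, 30 mol %), Oxone (2KHSO5·KHSO4·K2SO4), K2CO3, Bu4NHSO4, Na2B4O7/Na2EDTA buffer (pH about 10.5), MeCN/CH2(OMe)2 1:2, 0 °C
Reagents that add atoms: potassium peroxymonosulfate (the active salt of Oxone), [K+].[O-]S(=O)(=O)OO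
Why: KHSO5 turns the carbohydrate ketone into a chiral dioxirane, which hands one oxygen atom to the electron-rich C2''=C3'' alkene in a single concerted event through a spiro transition state, so both C–O bonds form on the same alkene face. This is the Shi asymmetric epoxidation, well established for trisubstituted alkenes including aryl-bound prenyl groups. The oxirane therefore closes by concerted [2+1] oxygen-atom transfer and not by a stepwise exo or endo cyclisation. The only new stereocentre, C2'', is set by the catalyst, and the ketone of D-fructose origin is expected to give the (R) oxirane carbon; C2, five bonds away, should have no say. The step needs chemoselectivity and face selectivity: the first is secured because ring B still carries Br at C3' and C5', so the 8-prenyl alkene is the only C=C, and the aryl ketone, aryl bromides and hindered aryl silyl ethers should not react with the dioxirane at 0 °C. The oxirane is temporary and only stores the C2'' oxygen and its configuration for step 10.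

Step 10
Reactants: 13 (2S)-2-[3,5-dibromo-4-(triisopropylsilyloxy)phenyl]-8-{[(2R)-3,3-dimethyloxiran-2-yl]methyl}-7-(triisopropylsilyloxy)chroman-4-one
Product: 14 (2S)-8-[(2R)-2-(tert-butyldimethylsilyloxy)-3-methylbut-3-enyl]-2-[3,5-dibromo-4-(triisopropylsilyloxy)phenyl]-7-(triisopropylsilyloxy)chroman-4-one
Conditions: TBSOTf, 2,6-lutidine, CH2Cl2, −78 → −20 °C
Reagents that add atoms: tert-butyldimethylsilyl triflate, CC(C)(C)[Si](C)(C)OS(=O)(=O)C(F)(F)F
Why: In this silyl triflate/amine isomerisation of an oxirane to an allylic silyl ether the silylated oxirane ionises at the tertiary C3'' and lutidine removes a methyl proton, so the C2''–O bond is never broken and the (R) configuration is retained, while at low temperature with this weak base enol silylation of the C4 ketone should be slow.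

Step 11
Reactants: 14 (2S)-8-[(2R)-2-(tert-butyldimethylsilyloxy)-3-methylbut-3-enyl]-2-[3,5-dibromo-4-(triisopropylsilyloxy)phenyl]-7-(triisopropylsilyloxy)chroman-4-one; 15 tributyl(3-methylbut-2-enyl)stannane
Product: 16 (2S)-8-[(2R)-2-(tert-butyldimethylsilyloxy)-3-methylbut-3-enyl]-2-[3,5-bis(3-methylbut-2-enyl)-4-(triisopropylsilyloxy)phenyl]-7-(triisopropylsilyloxy)chroman-4-one
Conditions: Pd(PPh3)4 (10 mol %), 15 (3 equiv), DMF (degassed), 100 °C
Reagents that add atoms: none
Why: In this twofold Stille coupling the zerovalent palladium inserts into each C–Br bond, the prenyl group is transferred from tin, and reductive elimination from the less hindered primary terminus of the allyl–palladium intermediate should give the linear prenyl groups, with no base present to open the flavanone.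

Step 12
Reactants: 16 (2S)-8-[(2R)-2-(tert-butyldimethylsilyloxy)-3-methylbut-3-enyl]-2-[3,5-bis(3-methylbut-2-enyl)-4-(triisopropylsilyloxy)phenyl]-7-(triisopropylsilyloxy)chroman-4-one
Product: 17 (2S)-7-hydroxy-2-[4-hydroxy-3,5-bis(3-methylbut-2-enyl)phenyl]-8-[(2R)-2-hydroxy-3-methylbut-3-enyl]chroman-4-one
Conditions: Bu4NF, AcOH (1:1), THF, 0 °C → rt
Reagents that add atoms: none
Why: Fluoride desilylation should cleave both aryl silyl ethers and the secondary allylic silyl ether, and the acetic acid buffer keeps the phenols protonated so that C2 is not scrambled through phenoxide-driven opening of the pyranone ring and the ortho-prenyl phenols do not cyclise.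

**Compound list**

1 | 7-hydroxychromone | O=c1ccoc2cc(O)ccc12 | starting material
2 | 3-chloro-3-methylbut-1-yne | C#CC(C)(C)Cl | starting material
3 | 7-(2-methylbut-3-yn-2-yloxy)chromen-4-one | O=c1ccoc2cc(OC(C)(C)C#C)ccc12 | intermediate
4 | 7-(2-methylbut-3-en-2-yloxy)chromen-4-one | O=c1ccoc2cc(OC(C)(C)C=C)ccc12 | intermediate
5 | 8-(3-methylbut-2-enyl)-8H-chromene-4,7-dione (ortho-dienone, not isolated, racemic at C8) | CC(C)=CCC1C(=O)C=CC2=C1OC=CC2=O | intermediate
6 | 7-hydroxy-8-(3-methylbut-2-enyl)chromen-4-one | CC(C)=CCc1c(O)ccc2c1occc2=O | intermediate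
7 | 8-(3-methylbut-2-enyl)-7-(triisopropylsilyloxy)chromen-4-one | CC(C)=CCc1c(O[Si](C(C)C)(C(C)C)C(C)C)ccc2c1occc2=O | intermediate
8 | 2,6-dibromophenol | Oc1c(Br)cccc1Br | starting material
9 | (2,6-dibromophenoxy)triisopropylsilane | CC(C)[Si](Oc1c(Br)cccc1Br)(C(C)C)C(C)C | intermediate
10 | 2-[3,5-dibromo-4-(triisopropylsilyloxy)phenyl]-4,4,5,5-tetramethyl-1,3,2-dioxaborolane | CC(C)[Si](Oc1c(Br)cc(cc1Br)B1OC(C)(C)C(C)(C)O1)(C(C)C)C(C)C | intermediate
11 | [3,5-dibromo-4-(triisopropylsilyloxy)phenyl]boronic acid | CC(C)[Si](Oc1c(Br)cc(cc1Br)B(O)O)(C(C)C)C(C)C | intermediate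
12 | (2S)-2-[3,5-dibromo-4-(triisopropylsilyloxy)phenyl]-8-(3-methylbut-2-enyl)-7-(triisopropylsilyloxy)chroman-4-one | CC(C)=CCc1c(O[Si](C(C)C)(C(C)C)C(C)C)ccc2c1O[C@H](c1cc(Br)c(O[Si](C(C)C)(C(C)C)C(C)C)c(Br)c1)CC2=O | intermediate
13 | (2S)-2-[3,5-dibromo-4-(triisopropylsilyloxy)phenyl]-8-{[(2R)-3,3-dimethyloxiran-2-yl]methyl}-7-(triisopropylsilyloxy)chroman-4-one | CC1(C)O[C@@H]1Cc1c(O[Si](C(C)C)(C(C)C)C(C)C)ccc2c1O[C@H](c1cc(Br)c(O[Si](C(C)C)(C(C)C)C(C)C)c(Br)c1)CC2=O | intermediate
14 | (2S)-8-[(2R)-2-(tert-butyldimethylsilyloxy)-3-methylbut-3-enyl]-2-[3,5-dibromo-4-(triisopropylsilyloxy)phenyl]-7-(triisopropylsilyloxy)chroman-4-one | C=C(C)[C@H](O[Si](C)(C)C(C)(C)C)Cc1c(O[Si](C(C)C)(C(C)C)C(C)C)ccc2c1O[C@H](c1cc(Br)c(O[Si](C(C)C)(C(C)C)C(C)C)c(Br)c1)CC2=O | intermediate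
15 | tributyl(3-methylbut-2-enyl)stannane | CCCC[Sn](CCCC)(CCCC)CC=C(C)C | starting material
16 | (2S)-8-[(2R)-2-(tert-butyldimethylsilyloxy)-3-methylbut-3-enyl]-2-[3,5-bis(3-methylbut-2-enyl)-4-(triisopropylsilyloxy)phenyl]-7-(triisopropylsilyloxy)chroman-4-one | C=C(C)[C@H](O[Si](C)(C)C(C)(C)C)Cc1c(O[Si](C(C)C)(C(C)C)C(C)C)ccc2c1O[C@H](c1cc(CC=C(C)C)c(O[Si](C(C)C)(C(C)C)C(C)C)c(CC=C(C)C)c1)CC2=O | intermediate
17 | (2S)-7-hydroxy-2-[4-hydroxy-3,5-bis(3-methylbut-2-enyl)phenyl]-8-[(2R)-2-hydroxy-3-methylbut-3-enyl]chroman-4-one | C=C(C)[C@H](O)Cc1c(O)ccc2c1O[C@H](c1cc(CC=C(C)C)c(O)c(CC=C(C)C)c1)CC2=O | target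

**Step count**

Total: 12 steps. Longest linear sequence: 9 steps (steps 1–4 and 8–12); the ring B branch (steps 5–7) joins at step 8.

**Steps most likely to fail**

Step 8. The 7-silyloxy group makes the chromone a weak acceptor, so insertion into the aryl–rhodium bond may be slower than protodeboronation. Face discrimination may also be incomplete, or enantiopurity at C2 may erode through base-promoted opening of the pyranone ring. The fallback gives up asymmetric C–C bond formation for a resolution and sets out from 7 and 11. A cationic divalent palladium catalyst, Pd(OCOCF3)2 with 2,2'-bipyridine in aqueous AcOH/THF at 60 °C, should add the aryl group without stereocontrol and without base to give the racemic flavanone F1. Asymmetric transfer hydrogenation under kinetic resolution follows, with RhCl(C5Me5)[(R,R)-TsDPEN] and HCO2H/Et3N in EtOAc. The catalyst antipode used is the one that reduces the (2R) ketone faster, expected to be (R,R); it should convert that enantiomer into the cis-(2R,4R)-flavan-4-ol F2, which is removed by chromatography. The unreduced (2S) ketone is recovered, and the route is rejoined at 12.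

Step 10. The cation at C3'' may be captured by the neighbouring silyloxy oxygen on C7, closing a dimethylchromane with loss of the silyl group. It may also undergo a 1,2-hydride shift to the C2'' ketone, or the C4 ketone may be enol-silylated. The fallback replaces the one-step isomerisation by hydrolytic opening and dehydration and sets out from 13. Dilute HClO4 in THF/H2O at 0 °C should open the oxirane with water at the tertiary C3'', leaving the C2''–O bond and its (R) configuration untouched, to give the (2''R)-2'',3''-diol F3. TBSCl and imidazole in DMF should silylate only the secondary hydroxyl, giving the C2'' silyl ether with free tertiary alcohol F4. SOCl2 in pyridine at 0 °C then dehydrates the tertiary alcohol towards a methyl group, and the route is rejoined at 14.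

Step 11. The prenyl group may be transferred through its tertiary terminus, giving 1,1-dimethylallyl isomers. The second coupling may stall at the bromide flanked by the bulky silyloxy group, and protodebromination may compete. The fallback separates C–C coupling from formation of the trisubstituted alkene and sets out from 14. Twofold Stille coupling with allyltributylstannane (Pd(PPh3)4, toluene, 100 °C), which transmetalates faster and has no regiochemical ambiguity, should give the 3',5'-diallyl compound F5. Cross-metathesis with 2-methylbut-2-ene as co-solvent, using the second-generation Grubbs catalyst RuCl2(=CHPh)(PCy3)(H2IMes) in CH2Cl2 at 40 °C, should convert both allyl groups into prenyl groups; the hindered 1,1-disubstituted alkene next to the silyloxy group should not take part. The route is rejoined at 16.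

**Further compounds**

F1 | step 8 | racemic 2-[3,5-dibromo-4-(triisopropylsilyloxy)phenyl]-8-(3-methylbut-2-enyl)-7-(triisopropylsilyloxy)chroman-4-one | CC(C)=CCc1c(O[Si](C(C)C)(C(C)C)C(C)C)ccc2c1OC(c1cc(Br)c(O[Si](C(C)C)(C(C)C)C(C)C)c(Br)c1)CC2=O
F2 | step 8 | (2R,4R)-2-[3,5-dibromo-4-(triisopropylsilyloxy)phenyl]-8-(3-methylbut-2-enyl)-7-(triisopropylsilyloxy)chroman-4-ol (2,4-cis) | CC(C)=CCc1c(O[Si](C(C)C)(C(C)C)C(C)C)ccc2c1O[C@@H](c1cc(Br)c(O[Si](C(C)C)(C(C)C)C(C)C)c(Br)c1)C[C@H]2O
F3 | step 10 | (2S)-2-[3,5-dibromo-4-(triisopropylsilyloxy)phenyl]-8-[(2R)-2,3-dihydroxy-3-methylbutyl]-7-(triisopropylsilyloxy)chroman-4-one | CC(C)(O)[C@H](O)Cc1c(O[Si](C(C)C)(C(C)C)C(C)C)ccc2c1O[C@H](c1cc(Br)c(O[Si](C(C)C)(C(C)C)C(C)C)c(Br)c1)CC2=O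
F4 | step 10 | (2S)-8-[(2R)-2-(tert-butyldimethylsilyloxy)-3-hydroxy-3-methylbutyl]-2-[3,5-dibromo-4-(triisopropylsilyloxy)phenyl]-7-(triisopropylsilyloxy)chroman-4-one | CC(C)(O)[C@H](O[Si](C)(C)C(C)(C)C)Cc1c(O[Si](C(C)C)(C(C)C)C(C)C)ccc2c1O[C@H](c1cc(Br)c(O[Si](C(C)C)(C(C)C)C(C)C)c(Br)c1)CC2=O
F5 | step 11 | (2S)-8-[(2R)-2-(tert-butyldimethylsilyloxy)-3-methylbut-3-enyl]-2-[3,5-diallyl-4-(triisopropylsilyloxy)phenyl]-7-(triisopropylsilyloxy)chroman-4-one | C=C(C)[C@H](O[Si](C)(C)C(C)(C)C)Cc1c(O[Si](C(C)C)(C(C)C)C(C)C)ccc2c1O[C@H](c1cc(CC=C)c(O[Si](C(C)C)(C(C)C)C(C)C)c(CC=C)c1)CC2=O
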